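## The problem

Compound 21 is a 2H-chromene whose benzene ring (ring A) carries five oxygen substituents: a free hydroxyl at C5, methyl ethers at C6, C7 and C8, and the ring oxygen O1 at C8a. Ring A is fused to a pyran ring (ring B) with a C3=C4 double bond and a fully substituted C2, which bears a methyl group and a two-carbon tether ending at the quaternary C1' of a 1,2,3-trimethylcyclohex-3-ene (ring C). Of the three stereocenters, C1' (S) and C2' (S) are neighbours in ring C with their methyl groups cis, so one ring-forming event can set each relative to the other. C2 (R) lies four bonds from C1' across a flexible CH2–CH2 tether, cannot be controlled by ring C, and needs a chiral catalyst of its own. Three parts are fragile, namely the 2H-chromene (acid or light opens it to an ortho-quinone methide and erases C2), the electron-rich phenol (easily oxidised) and the C3'=C4' double bond (acid moves it to C2'=C3' and destroys C2'), so the late steps must be neutral and non-oxidising. Ring A hides a symmetry: O1 and the C5 hydroxyl flank C4a in the same way, so the arene is a 2-substituted 4,5,6-trimethoxyresorcinol whose two hydroxyl groups are equivalent. The feature that invites the key step is ring C: the sequence C1'(quaternary)–C2'H(CH3)–C3'(CH3)=C4'H–C5'H2–C6'H2 maps onto a [4+2] adduct in which a diene contributes C2' to C5' and a 1,1-disubstituted alkene contributes C1' and C6'. The C1' methyl group can pass through that step as a formyl group that activates the alkene and binds a chiral Lewis acid.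

## Retrosynthesis

**Ring B, C3=C4.** Target 21 is opened at the C3=C4 double bond to diene ether 20, which has a vinyl group on C4a and a vinyl group on C2. Among the bonds of ring B this is the only one that can be formed under neutral conditions without touching C2; closing at O1–C8a or C4–C4a would need strong base, acid or a cation next to C2. In 20 the arene and the side chain are held together by the O1–C2 bond alone. The forward ring-closing metathesis must join the two monosubstituted alkenes and leave the trisubstituted C3'=C4' alone.

**O1–C2.** Cutting the ether bond of 20 gives the symmetric diol 19 and the allylic methyl carbonate 13, halving the molecule and creating C2 in the same step. The other polarity, a tertiary alkoxide arylated by the arene, would ask a hindered alkoxide to couple with an electron-rich ring. Here the phenoxide is the nucleophile and the tertiary carbon is the electrophilic terminus of a π-allyl palladium complex. The forward step must attack the substituted terminus, take its face selectivity from a chiral diphosphine, and stop after one etherification. Because the hydroxyls of 19 are equivalent, either gives 20.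

**The arene.** The vinyl group of 19 is traced to the formyl group of aldehyde 18. In diol 16 the carbon between the two hydroxyls is the only unsubstituted ring position, so formylation has no regiochemical choice. The hydroxyls of 16 come from the bromine atoms of 15, and 15 from twofold bromination of commercial 1,2,3-trimethoxybenzene 14. Each precursor is simpler by one substituent; the forward steps must work on a very electron-rich ring without oxidising it.

**The side-chain alkene.** Carbonate 13 comes from allylic alcohol 12 and this from ester 11. Cutting the trisubstituted double bond of 11 leads to methyl ketone 8 and phosphonate 9. Ketone 8 holds all of ring C with both stereocenters, and the three steps back to it are routine. The olefination must give the (E)-alkene, since alkene geometry and ligand together decide the configuration at C2.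

**Functional groups on ring C.** The methyl ketone of 8 is taken back to the terminal alkene of hydrocarbon 7, and the C1' methyl group of 7 to the formyl group of aldehyde 5. A ketone acetal in this position was considered and set aside: in the key step it would compete with the formyl oxygen for the cationic boron acid and could be opened to an oxocarbenium ion in the presence of a nucleophilic diene. A but-3-enyl group is invisible to that catalyst, survives hydrazine and hydroxide, and is unmasked in one oxidation, so the step count is unchanged.

**Ring C (key disconnection).** Aldehyde 5 is cut at C1'–C2' and C5'–C6' into 2-methylidenehex-5-enal 3 and (E)-3-methylpenta-1,3-diene 4. Alkylating a cyclohexanone enolate or a conjugate addition would build the quaternary centre and its neighbour in separate steps and would still have to place the double bond. The cycloaddition sets C1', C2' and the alkene position at once from two small achiral pieces. The forward reaction must bond the methyl-bearing diene terminus to the α-carbon of the enal, hold the formyl group endo, and select one face of the enal.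

**The dienophile.** Enal 3 arises by α-methylenation of hex-5-enal 2, which comes from oxidation of commercial hex-5-en-1-ol 1.

## Roads not taken

Alternative 1: All three bonds that tie ring B to the arene and to C2 (C8a–O1, C4a–C4, O1–C2) are cut at once. The pieces are an aryne precursor A3 (the bis-triflate of diol 16 silylated between the two oxygens) and the side-chain enal A2 (one oxidation from alcohol 12). Fluoride would turn A3 into the corresponding aryne, which keeps one triflate next to the triple bond. The aldehyde oxygen adds to the aryne carbon remote from the triflate, the four-membered adduct opens to an ortho-quinone methide, and oxa-6π closure gives chromenyl triflate A1, whose triflate must then be cleaved to the C5 hydroxyl. The merits are convergence, no vinylarene, no metathesis, and a symmetric aryne precursor whose triflate steers the regiochemistry. The weak point is C2: it is formed in a thermal electrocyclisation whose only stereocenters are four bonds away, so A1 would form as a mixture of both configurations at C2. Enals with γ-hydrogens also offer the aryne other reaction paths. In step count this road is about level with the chosen endgame (oxidation, cascade, triflate removal against steps 8, 13 and 14), and it is better in convergence and in avoiding the sensitive diol 19. The chosen plan sets catalyst control of C2 against it.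

Alternative 2: The benzene ring itself is cut (C5–C4a and the ring carbons C5 to C8), leaving cyclobutenone A5, a 4-methoxycyclobutenone that carries a dihydropyran holding C2, the side chain and a C4 silyl ether. Heating opens the four-membered ring to a dienylketene that closes by 6π electrocyclisation and tautomerises to phenol A4, with the C5 hydroxyl free and the three methyl ethers in place. Desilylation and dehydration must then install C3=C4. Its strength is regiochemical certainty: the five oxygens arrive in defined positions and the free hydroxyl is differentiated by the mechanism, with no reliance on electrophilic substitution of an arene. Its weaknesses are length and order. The pyran fragment must be built with C2 already set, which is a separate asymmetric problem. The arene is assembled last on the most valuable intermediate. The final dehydration passes through a benzylic cation next to the acid-labile pyran ring. The chosen plan is weaker on the arene, where it trusts the regiochemistry of step 9, but is much shorter and keeps the arene as a cheap separate branch.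

Alternative 3: Only C8a–O1 is cut. The precursor A7 is a (Z)-configured tertiary allylic alcohol whose aryl ring carries a bromide at C8a and a methoxymethyl ether at C5. Pd(OAc)2 with a bulky biarylphosphine and Cs2CO3 would couple the tertiary alkoxide with the bromide to give the protected chromene A6, and removal of the methoxymethyl group would give the target. Here C2 is a tertiary alcohol set before the ring closure and untouched by it, so its configuration is more secure than in the chosen plan, and no branched-against-linear question arises. The costs are these: the coupling joins a tertiary alkoxide to an electron-rich bromide with two ortho substituents, the hardest case for this reaction; the (Z)-alkene needs a stereoselective synthesis; the arene must be desymmetrised (bromide on one side, protected hydroxyl on the other); and the final deprotection uses acid on an acid-labile chromene. The chosen plan sets against the better-secured C2 of this road a shorter sequence, an unprotected symmetric arene (diol 19) and a neutral last step.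

Key step: step 3

Assumption (step 3): the facial sense is taken to follow the model established for 2-methylacrolein with this catalyst class, under which the (S)-catalyst gives 5; if the opposite sense is found, the (R)-catalyst is used and nothing else changes.

Assumption (step 13): with the (E)-carbonate 13 the (R,R)-ligand is taken to give the (R)-ether 20; if the opposite sense is found, the (S,S)-ligand is used and nothing else changes.

## Route

Step 1
Reactants: 1 hex-5-en-1-ol
Product: 2 hex-5-enal
Conditions: PhI(OAc)2 (1.1 equiv), TEMPO (10 mol%), CH2Cl2, rt
Reagents that add atoms: none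
Why: Nitroxyl-catalysed oxidation of a primary alcohol stops at the aldehyde and leaves the terminal alkene alone; the volatile aldehyde is carried on as a concentrated solution.

Step 2
Reactants: 2 hex-5-enal
Product: 3 2-methylidenehex-5-enal
Conditions: 37% aq. CH2O, pyrrolidine (10 mol%), EtCO2H (10 mol%), i-PrOH, 45 °C
Reagents that add atoms: formaldehyde, C=O
Why: Amine–acid-catalysed α-methylenation (Mannich condensation, then loss of the amine) is a standard route from unbranched aldehydes to 2-substituted acroleins; 3 is distilled and used fresh.

Step 3
Reactants: 3 2-methylidenehex-5-enal; 4 (3E)-3-methylpenta-1,3-diene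
Product: 5 (1S,2R)-1-(but-3-en-1-yl)-2,3-dimethylcyclohex-3-ene-1-carbaldehyde
Conditions: (3aS)-1-(2-methylphenyl)-3,3-diphenyltetrahydro-1H,3H-pyrrolo[1,2-c][1,3,2]oxazaborole (20 mol%), HN(SO2CF3)2 (18 mol%), diene (commercial E/Z mixture) in fourfold excess, CH2Cl2, −78 to −40 °C; Et3N quench at −78 °C
Reagents that add atoms: none
Why: The formyl oxygen of 3 binds the cationic boron and the s-trans enal undergoes a concerted, asynchronous, suprafacial [4+2] cycloaddition with the s-cis (E)-diene, an addition in which every atom of 3 and 4 ends in 5; the closest known reaction type is the oxazaborolidinium-catalysed Diels–Alder reaction of 2-methyl- and 2-bromoacrolein with acyclic dienes. Ring C closes by bimolecular union of the four-carbon unit C2'–C5' with the two-carbon unit C1'=C6', bond formation being more advanced between the two CH2 termini (C5'–C6') than between the methyl-bearing terminus and the α-carbon (C1'–C2'). The required regiochemistry (methyl-bearing diene terminus to the α-carbon) is favoured by the terminal methyl group and by the unhindered leading bond, and is opposed only by the weaker pull of the internal methyl group. C1' is set by the catalyst: the formyl C–H contact to the ring oxygen and stacking over a phenyl group shield one face, so the diene adds to the Si face at C2 of 3. C2' is set relative to C1' by formyl-endo topicity together with the (E)-geometry of 4, which places the C2' methyl cis to the formyl group. Only the (E)-isomer of the commercial mixture can adopt the s-cis conformation, so the (Z)-isomer passes through unchanged, and the but-3-enyl group is neither a dienophile nor a Lewis base. The cold quench prevents acid-promoted closure of the formyl group onto C3'=C4'.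

Step 4
Reactants: 5 (1S,2R)-1-(but-3-en-1-yl)-2,3-dimethylcyclohex-3-ene-1-carbaldehyde
Product: 7 (5R,6S)-5-(but-3-en-1-yl)-1,5,6-trimethylcyclohex-1-ene, via aldehyde hydrazone 6 (not isolated)
Conditions: N2H4·H2O, diethylene glycol, 120 °C; then KOH, 200 °C, argon
Reagents that add atoms: hydrazine, NN (its nitrogen atoms stay in intermediate 6 only and leave as N2)
Why: Wolff–Kishner reduction in the Huang-Minlon mode turns the non-enolisable neopentyl aldehyde into the C1' methyl group; C1' is quaternary and C2' is not acidic, so neither is touched, and the isolated alkenes survive under argon.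

Step 5
Reactants: 7 (5R,6S)-5-(but-3-en-1-yl)-1,5,6-trimethylcyclohex-1-ene
Product: 8 4-[(1S,2S)-1,2,3-trimethylcyclohex-3-en-1-yl]butan-2-one
Conditions: PdCl2 (10 mol%), CuCl (1 equiv), O2 (1 atm), DMF/H2O 7:1, rt
Reagents that add atoms: water, O
Why: Tsuji–Wacker oxidation is selective for the monosubstituted alkene and gives the methyl ketone by Markovnikov hydroxypalladation; the trisubstituted ring alkene is not oxidised, and CuCl only shuttles electrons to O2, which ends as water.

Step 6
Reactants: 8 4-[(1S,2S)-1,2,3-trimethylcyclohex-3-en-1-yl]butan-2-one; 9 triethyl phosphonoacetate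
Product: 11 ethyl (2E)-3-methyl-5-[(1S,2S)-1,2,3-trimethylcyclohex-3-en-1-yl]pent-2-enoate, via sodium phosphonoacetate carbanion 10 (not isolated)
Conditions: NaH, THF, 0 °C; then 8, reflux; chromatographic removal of the minor (Z)-ester
Reagents that add atoms: none
Why: Horner–Wadsworth–Emmons olefination of a methyl ketone should favour the (E)-enoate; the minor (Z)-isomer is removed here because alkene geometry decides the configuration at C2 in step 13.

Step 7
Reactants: 11 ethyl (2E)-3-methyl-5-[(1S,2S)-1,2,3-trimethylcyclohex-3-en-1-yl]pent-2-enoate
Product: 12 (2E)-3-methyl-5-[(1S,2S)-1,2,3-trimethylcyclohex-3-en-1-yl]pent-2-en-1-ol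
Conditions: i-Bu2AlH (2.5 equiv), CH2Cl2, −78 to 0 °C; aq. potassium sodium tartrate
Reagents that add atoms: none
Why: 1,2-Reduction of an enoate by i-Bu2AlH gives the allylic alcohol without changing the alkene geometry.

Step 8
Reactants: 12 (2E)-3-methyl-5-[(1S,2S)-1,2,3-trimethylcyclohex-3-en-1-yl]pent-2-en-1-ol
Product: 13 methyl (2E)-3-methyl-5-[(1S,2S)-1,2,3-trimethylcyclohex-3-en-1-yl]pent-2-en-1-yl carbonate
Conditions: ClCO2Me, pyridine, CH2Cl2, 0 °C
Reagents that add atoms: methyl chloroformate, COC(=O)Cl
Why: Acylation of a primary allylic alcohol; the carbonate is the leaving group that zerovalent palladium ionises in step 13 and it supplies the base for the phenol.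

Step 9
Reactants: 14 1,2,3-trimethoxybenzene
Product: 15 1,5-dibromo-2,3,4-trimethoxybenzene
Conditions: N-bromosuccinimide (2.1 equiv), MeCN, 0 °C to rt
Reagents that add atoms: N-bromosuccinimide, O=C1CCC(=O)N1Br
Why: Electrophilic aromatic bromination; each bromine should enter ortho to one outer methoxy group and para to the other, while the position between them is activated only by the twisted central methoxy group.

Step 10
Reactants: 15 1,5-dibromo-2,3,4-trimethoxybenzene
Product: 16 4,5,6-trimethoxybenzene-1,3-diol
Conditions: Pd2(dba)3 (2 mol%), 2-di-tert-butylphosphino-2',4',6'-triisopropylbiphenyl (8 mol%), KOH (6 equiv), 1,4-dioxane/H2O 1:1, 100 °C, degassed; then aq. HCl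
Reagents that add atoms: potassium hydroxide, [K+].[OH-]
Why: Palladium-catalysed C–O coupling of aryl bromides with hydroxide, followed by acidification, gives the phenols; exclusion of air protects the electron-rich diol.

Step 11
Reactants: 16 4,5,6-trimethoxybenzene-1,3-diol
Product: 18 2,6-dihydroxy-3,4,5-trimethoxybenzaldehyde, via aryl iminium chloride 17 (not isolated)
Conditions: POCl3 (1.2 equiv), DMF (1.5 equiv), MeCN, 0 °C to rt; then H2O, 50 °C
Reagents that add atoms: N,N-dimethylformamide, CN(C)C=O; water, O; phosphoryl chloride, O=P(Cl)(Cl)Cl (chloride counter-ion of 17 only)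
Why: Vilsmeier–Haack formylation; the carbon flanked by both hydroxyl groups is the only free ring position and is strongly activated, as in the formylation of phloroglucinol, and any aryl formate is hydrolysed on work-up.

Step 12
Reactants: 18 2,6-dihydroxy-3,4,5-trimethoxybenzaldehyde
Product: 19 2-ethenyl-4,5,6-trimethoxybenzene-1,3-diol
Conditions: Ph3PCH3Br (3.5 equiv), KOt-Bu (3.5 equiv), THF, 0 °C to rt; aq. NH4Cl; kept cold with a trace of 2,6-di-tert-butyl-4-methylphenol
Reagents that add atoms: methyltriphenylphosphonium bromide, C[P+](c1ccccc1)(c1ccccc1)c1ccccc1.[Br-]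
Why: Wittig methylenation with excess ylide; two equivalents of base are spent on the phenols and the non-stabilised ylide still adds to the aldehyde of the dianion, as in the conversion of hydroxybenzaldehydes into hydroxystyrenes.

Step 13
Reactants: 13 methyl (2E)-3-methyl-5-[(1S,2S)-1,2,3-trimethylcyclohex-3-en-1-yl]pent-2-en-1-yl carbonate; 19 2-ethenyl-4,5,6-trimethoxybenzene-1,3-diol
Product: 20 2-ethenyl-4,5,6-trimethoxy-3-{[(3R)-3-methyl-5-[(1S,2S)-1,2,3-trimethylcyclohex-3-en-1-yl]pent-1-en-3-yl]oxy}phenol
Conditions: Pd2(dba)3·CHCl3 (2 mol%), N,N'-[(1R,2R)-cyclohexane-1,2-diyl]bis[2-(diphenylphosphanyl)benzamide] (6 mol%), diol in twofold excess, CH2Cl2, rt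
Reagents that add atoms: none
Why: Palladium-catalysed asymmetric allylic etherification (Tsuji–Trost reaction of a phenol): ionisation of 13 gives a π-allyl complex and methoxide, which deprotonates 19, and the phenoxide attacks the more substituted allyl terminus, as this ligand class favours for geranyl-type carbonates. C2 is set by the ligand, which selects the alkene face that is ionised and hence the face attacked; C1' and C2' are too remote to interfere. The two hydroxyls of 19 are equivalent, and the excess of 19 (recovered) limits double etherification.

Step 14
Reactants: 20 2-ethenyl-4,5,6-trimethoxy-3-{[(3R)-3-methyl-5-[(1S,2S)-1,2,3-trimethylcyclohex-3-en-1-yl]pent-1-en-3-yl]oxy}phenol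
Product: 21 (2R)-6,7,8-trimethoxy-2-methyl-2-{2-[(1S,2S)-1,2,3-trimethylcyclohex-3-en-1-yl]ethyl}-2H-chromen-5-ol
Conditions: RuCl2(=CHPh)(PCy3)(H2IMes) (second-generation Grubbs catalyst, 5 mol%), CH2Cl2 (0.01 M), 40 °C
Reagents that add atoms: none
Why: Ring-closing metathesis between the styrene and the vinyl group on C2 closes the six-membered pyran ring at C3=C4 with loss of ethene; the catalyst enters at the styrene, the trisubstituted C3'=C4' is inert, and the neutral conditions leave C2 and the free phenol untouched.

## Compound list

1 | hex-5-en-1-ol | C=CCCCCO | starting material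
2 | hex-5-enal | C=CCCCC=O | intermediate
3 | 2-methylidenehex-5-enal | C=CCCC(=C)C=O | intermediate
4 | (3E)-3-methylpenta-1,3-diene (bought as the E/Z mixture) | C=C/C(C)=C/C | starting material
5 | (1S,2R)-1-(but-3-en-1-yl)-2,3-dimethylcyclohex-3-ene-1-carbaldehyde (formyl cis to the C2' methyl) | C=CCC[C@]1(C=O)CCC=C(C)[C@H]1C | intermediate
6 | (E)-{[(1S,2R)-1-(but-3-en-1-yl)-2,3-dimethylcyclohex-3-en-1-yl]methylidene}hydrazine | C=CCC[C@]1(/C=N/N)CCC=C(C)[C@H]1C | intermediate (not isolated)
7 | (5R,6S)-5-(but-3-en-1-yl)-1,5,6-trimethylcyclohex-1-ene | C=CCC[C@]1(C)CCC=C(C)[C@H]1C | intermediate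
8 | 4-[(1S,2S)-1,2,3-trimethylcyclohex-3-en-1-yl]butan-2-one | CC(=O)CC[C@]1(C)CCC=C(C)[C@H]1C | intermediate
9 | triethyl phosphonoacetate | CCOC(=O)CP(=O)(OCC)OCC | starting material
10 | sodium (diethoxyphosphoryl)(ethoxycarbonyl)methanide | [Na+].CCOC(=O)[CH-]P(=O)(OCC)OCC | intermediate (not isolated)
11 | ethyl (2E)-3-methyl-5-[(1S,2S)-1,2,3-trimethylcyclohex-3-en-1-yl]pent-2-enoate | CCOC(=O)/C=C(\C)CC[C@]1(C)CCC=C(C)[C@H]1C | intermediate
12 | (2E)-3-methyl-5-[(1S,2S)-1,2,3-trimethylcyclohex-3-en-1-yl]pent-2-en-1-ol | OC/C=C(\C)CC[C@]1(C)CCC=C(C)[C@H]1C | intermediate
13 | methyl (2E)-3-methyl-5-[(1S,2S)-1,2,3-trimethylcyclohex-3-en-1-yl]pent-2-en-1-yl carbonate | COC(=O)OC/C=C(\C)CC[C@]1(C)CCC=C(C)[C@H]1C | intermediate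
14 | 1,2,3-trimethoxybenzene | COc1cccc(OC)c1OC | starting material
15 | 1,5-dibromo-2,3,4-trimethoxybenzene | COc1c(Br)cc(Br)c(OC)c1OC | intermediate
16 | 4,5,6-trimethoxybenzene-1,3-diol | COc1c(O)cc(O)c(OC)c1OC | intermediate
17 | N-[(2,6-dihydroxy-3,4,5-trimethoxyphenyl)methylidene]-N-methylmethanaminium chloride | C[N+](C)=Cc1c(O)c(OC)c(OC)c(OC)c1O.[Cl-] | intermediate (not isolated)
18 | 2,6-dihydroxy-3,4,5-trimethoxybenzaldehyde | COc1c(O)c(C=O)c(O)c(OC)c1OC | intermediate
19 | 2-ethenyl-4,5,6-trimethoxybenzene-1,3-diol | C=Cc1c(O)c(OC)c(OC)c(OC)c1O | intermediate
20 | 2-ethenyl-4,5,6-trimethoxy-3-{[(3R)-3-methyl-5-[(1S,2S)-1,2,3-trimethylcyclohex-3-en-1-yl]pent-1-en-3-yl]oxy}phenol | C=Cc1c(O)c(OC)c(OC)c(OC)c1O[C@](C)(CC[C@]1(C)CCC=C(C)[C@H]1C)C=C | intermediate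
21 | (2R)-6,7,8-trimethoxy-2-methyl-2-{2-[(1S,2S)-1,2,3-trimethylcyclohex-3-en-1-yl]ethyl}-2H-chromen-5-ol | COc1c(O)c2c(c(OC)c1OC)O[C@](C)(CC[C@]1(C)CCC=C(C)[C@H]1C)C=C2 | target

## Step count and least certain steps

Total: 14 steps. Longest linear sequence: 10 steps (steps 1 to 8, 13 and 14, from 1). The arene branch is 4 steps (steps 9 to 12, from 14).

**Step 3 (key step).** The likeliest failure is leakage to the other regiochemistry, with the methyl-bearing diene terminus bonding to C6'. This diene is untested with a 2-alkylacrolein, and its internal methyl group works against the terminal one. Lower endo preference or face selectivity with a long-chain enal is the second concern. The fallback sets out from 3 and returns at 5. Commercial (E)-3-methylpent-3-en-2-one is silylated (i-Pr3SiOSO2CF3, Et3N) to (3E)-3-methyl-2-{[tri(propan-2-yl)silyl]oxy}penta-1,3-diene F1. In F1 the 2-silyloxy group and the terminal methyl group both send the unsubstituted terminus to C6', and 2-silyloxydienes are the best-documented partners of 2-substituted acroleins with this catalyst. Cycloaddition with 3 under the conditions of step 3 should give (1S,2R)-1-(but-3-en-1-yl)-2,3-dimethyl-4-{[tri(propan-2-yl)silyl]oxy}cyclohex-3-ene-1-carbaldehyde F2. CsF and PhN(SO2CF3)2 in 1,2-dimethoxyethane convert the silyl enol ether into (3R,4S)-4-(but-3-en-1-yl)-4-formyl-2,3-dimethylcyclohex-1-en-1-yl trifluoromethanesulfonate F3. Reduction of the triflate (Pd(OAc)2, PPh3, HCO2H, n-Bu3N, DMF, 60 °C) gives 5. The cost is two extra steps.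

**Step 13.** The likeliest failures are attack of the phenoxide at the unsubstituted allyl terminus (a linear ether), incomplete face selection, and a second etherification. A phenoxide flanked by two ortho substituents is a hindered nucleophile, and intermolecular tertiary-ether formation from acyclic trisubstituted carbonates is the least secure class of this reaction. The fallback sets out from 12 and 16 and returns at 21. Oxidation of 12 with MnO2 in CH2Cl2 gives (2E)-3-methyl-5-[(1S,2S)-1,2,3-trimethylcyclohex-3-en-1-yl]pent-2-enal F4. Heating F4 with diol 16 and catalytic ethylenediammonium diacetate in toluene brings about condensation at the only free ring carbon of 16, formation of the ortho-quinone methide, and oxa-6π closure. This gives the chromene directly with no regiochemical question, but without control at C2. The target 21 must then be separated by preparative chromatography on a chiral stationary phase from its epimer (2S)-6,7,8-trimethoxy-2-methyl-2-{2-[(1S,2S)-1,2,3-trimethylcyclohex-3-en-1-yl]ethyl}-2H-chromen-5-ol F5. This fallback secures material; it gives up the catalyst control that is the reason for step 13.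

**Step 12.** The likeliest failures are sluggish olefination of the doubly deprotonated aldehyde and oligomerisation of the electron-rich vinyl diol on concentration; both come from the two free hydroxyls next to the reacting carbon. The fallback sets out from 18 and 13 and returns at 20. Aldehyde 18 is used as the nucleophile under the conditions of step 13; after the first etherification the remaining hydroxyl is hydrogen-bonded to the formyl oxygen and should react less readily. The product is 2-hydroxy-3,4,5-trimethoxy-6-{[(3R)-3-methyl-5-[(1S,2S)-1,2,3-trimethylcyclohex-3-en-1-yl]pent-1-en-3-yl]oxy}benzaldehyde F6. Wittig methylenation of this mono-phenol (Ph3PCH3Br, KOt-Bu, THF) gives 20, which goes straight into step 14. The vinyl group then never exists on a free diol, at the cost of one more step in the longest sequence.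

**Step 10.** The likeliest failure is stalling after the first C–O coupling, because the bromophenoxide formed is electron-rich and adds slowly to zerovalent palladium; reductive loss of bromine is the second concern. The fallback sets out from 15 and returns at 16. Twofold Miyaura borylation (bis(pinacolato)diboron, PdCl2(dppf), KOAc, 1,4-dioxane, 90 °C) converts both bromides while the ring is still neutral and gives 2,2'-(4,5,6-trimethoxy-1,3-phenylene)bis(4,4,5,5-tetramethyl-1,3,2-dioxaborolane) F7. Oxidation with H2O2 and NaOH gives 16.

**Step 4.** The likeliest failures are azine formation or incomplete breakdown of the hindered hydrazone, reduction of the terminal alkene by diimide if air enters, and evaporative loss of the hydrocarbon. The fallback sets out from 5 and returns at 7. NaBH4 in MeOH gives [(1S,2R)-1-(but-3-en-1-yl)-2,3-dimethylcyclohex-3-en-1-yl]methanol F8. Methanesulfonyl chloride and Et3N give [(1S,2R)-1-(but-3-en-1-yl)-2,3-dimethylcyclohex-3-en-1-yl]methyl methanesulfonate F9. LiBHEt3 in refluxing THF displaces the neopentyl sulfonate with hydride to give 7.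

## Further compounds

F1 | step 3 | (3E)-3-methyl-2-{[tri(propan-2-yl)silyl]oxy}penta-1,3-diene | C=C(O[Si](C(C)C)(C(C)C)C(C)C)/C(C)=C/C
F2 | step 3 | (1S,2R)-1-(but-3-en-1-yl)-2,3-dimethyl-4-{[tri(propan-2-yl)silyl]oxy}cyclohex-3-ene-1-carbaldehyde | C=CCC[C@]1(C=O)CCC(O[Si](C(C)C)(C(C)C)C(C)C)=C(C)[C@H]1C
F3 | step 3 | (3R,4S)-4-(but-3-en-1-yl)-4-formyl-2,3-dimethylcyclohex-1-en-1-yl trifluoromethanesulfonate | C=CCC[C@]1(C=O)CCC(OS(=O)(=O)C(F)(F)F)=C(C)[C@H]1C
F4 | step 13 | (2E)-3-methyl-5-[(1S,2S)-1,2,3-trimethylcyclohex-3-en-1-yl]pent-2-enal | O=C/C=C(\C)CC[C@]1(C)CCC=C(C)[C@H]1C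
F5 | step 13 | (2S)-6,7,8-trimethoxy-2-methyl-2-{2-[(1S,2S)-1,2,3-trimethylcyclohex-3-en-1-yl]ethyl}-2H-chromen-5-ol | COc1c(O)c2c(c(OC)c1OC)O[C@@](C)(CC[C@]1(C)CCC=C(C)[C@H]1C)C=C2
F6 | step 12 | 2-hydroxy-3,4,5-trimethoxy-6-{[(3R)-3-methyl-5-[(1S,2S)-1,2,3-trimethylcyclohex-3-en-1-yl]pent-1-en-3-yl]oxy}benzaldehyde | O=Cc1c(O)c(OC)c(OC)c(OC)c1O[C@](C)(CC[C@]1(C)CCC=C(C)[C@H]1C)C=C
F7 | step 10 | 2,2'-(4,5,6-trimethoxy-1,3-phenylene)bis(4,4,5,5-tetramethyl-1,3,2-dioxaborolane) | COc1c(B2OC(C)(C)C(C)(C)O2)cc(B2OC(C)(C)C(C)(C)O2)c(OC)c1OC
F8 | step 4 | [(1S,2R)-1-(but-3-en-1-yl)-2,3-dimethylcyclohex-3-en-1-yl]methanol | C=CCC[C@]1(CO)CCC=C(C)[C@H]1C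
F9 | step 4 | [(1S,2R)-1-(but-3-en-1-yl)-2,3-dimethylcyclohex-3-en-1-yl]methyl methanesulfonate | C=CCC[C@]1(COS(C)(=O)=O)CCC=C(C)[C@H]1C
A1 | alternative 1 | (2R)-6,7,8-trimethoxy-2-methyl-2-{2-[(1S,2S)-1,2,3-trimethylcyclohex-3-en-1-yl]ethyl}-2H-chromen-5-yl trifluoromethanesulfonate | COc1c(OS(=O)(=O)C(F)(F)F)c2c(c(OC)c1OC)O[C@](C)(CC[C@]1(C)CCC=C(C)[C@H]1C)C=C2
A2 | alternative 1 | (2E)-3-methyl-5-[(1S,2S)-1,2,3-trimethylcyclohex-3-en-1-yl]pent-2-enal | O=C/C=C(\C)CC[C@]1(C)CCC=C(C)[C@H]1C
A3 | alternative 1 | 4,5,6-trimethoxy-2-(trimethylsilyl)-1,3-phenylene bis(trifluoromethanesulfonate) | COc1c(OS(=O)(=O)C(F)(F)F)c([Si](C)(C)C)c(OS(=O)(=O)C(F)(F)F)c(OC)c1OC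
A4 | alternative 2 | (2R)-4-[(tert-butyldimethylsilyl)oxy]-6,7,8-trimethoxy-2-methyl-2-{2-[(1S,2S)-1,2,3-trimethylcyclohex-3-en-1-yl]ethyl}-3,4-dihydro-2H-chromen-5-ol | COc1c(O)c2c(c(OC)c1OC)O[C@](C)(CC[C@]1(C)CCC=C(C)[C@H]1C)CC2O[Si](C)(C)C(C)(C)C
A5 | alternative 2 | 4-[(2R)-4-[(tert-butyldimethylsilyl)oxy]-2-methyl-2-{2-[(1S,2S)-1,2,3-trimethylcyclohex-3-en-1-yl]ethyl}-3,4-dihydro-2H-pyran-6-yl]-2,3,4-trimethoxycyclobut-2-en-1-one | COC1=C(OC)C(OC)(C2=CC(O[Si](C)(C)C(C)(C)C)C[C@@](C)(CC[C@]3(C)CCC=C(C)[C@H]3C)O2)C1=O
A6 | alternative 3 | (2R)-6,7,8-trimethoxy-5-(methoxymethoxy)-2-methyl-2-{2-[(1S,2S)-1,2,3-trimethylcyclohex-3-en-1-yl]ethyl}-2H-chromene | COc1c(OCOC)c2c(c(OC)c1OC)O[C@](C)(CC[C@]1(C)CCC=C(C)[C@H]1C)C=C2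
A7 | alternative 3 | (1Z,3R)-1-[2-bromo-3,4,5-trimethoxy-6-(methoxymethoxy)phenyl]-3-methyl-5-[(1S,2S)-1,2,3-trimethylcyclohex-3-en-1-yl]pent-1-en-3-ol | COCOc1c(OC)c(OC)c(OC)c(Br)c1/C=C\[C@](C)(O)CC[C@]1(C)CCC=C(C)[C@H]1C
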